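The ring is numbered C1 (quaternary carbinol carbon carrying C7H2OBz), C2 (CHOH), C3 and C4 (CH2), C5 (CHOBz), C6 (CHOH). The oxygen-bearing carbons C2 and C5 are 1,4-related across C3–C4 of the cyclohexane ring, so both can come from carbonyl groups if C3 reacts as a homoenolate. The route stores C3–C4–C5 as a cyclopropanol on C6 of an L-tartrate-derived trans-dioxolane whose quaternary C1 carries the C2 aldehyde and C7H2OBn. One operation opens the cyclopropanol to a β-zincio ketone and adds C3 to C2, which closes the six-membered ring, unmasks the C5 ketone and sets C2. Reduction, inversion with benzoate and protecting-group exchange complete the target.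

Key step: step 4

Remark: the C1–C7 numbering above is kept for every intermediate; the commercial acetonide of dimethyl L-tartrate is the chiral starting material, and step 1 assumes that its enolate is alkylated cis to the neighbouring ester.

Step 1
Reactants: 1 dimethyl (4R,5R)-2,2-dimethyl-1,3-dioxolane-4,5-dicarboxylate; 2 benzyl chloromethyl ether
Product: 4 dimethyl (4R,5R)-4-[(benzyloxy)methyl]-2,2-dimethyl-1,3-dioxolane-4,5-dicarboxylate, via lithium enolate 3 (not isolated)
Conditions: LiN(iPr)2 (1.1 equiv), THF–DMPU, −78 °C; then BnOCH2Cl, −78 → −50 °C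
Reagents that add atoms: benzyl chloromethyl ether, ClCOCc1ccccc1
Why: Alkylation of an ester enolate: enolate 3 should survive at −78 °C because its β C–O bond lies in the ring plane, orthogonal to the enolate π system, and the electrophile should enter cis to the neighbouring ester, the face preferred in alkylations of this enolate, so the esters stay trans and quaternary C1 is set (4R) while C6 keeps its tartrate configuration.

Step 2
Reactants: 4 dimethyl (4R,5R)-4-[(benzyloxy)methyl]-2,2-dimethyl-1,3-dioxolane-4,5-dicarboxylate; 5 ethylmagnesium bromide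
Product: 6 methyl (4R,5S)-4-[(benzyloxy)methyl]-5-(1-hydroxycyclopropyl)-2,2-dimethyl-1,3-dioxolane-4-carboxylate
Conditions: Ti(OiPr)4 (0.3 equiv), EtMgBr (2.2 equiv, slow addition), THF, 0 °C → rt; aq NH4Cl
Reagents that add atoms: ethylmagnesium bromide, CC[Mg]Br
Why: Kulinkovich cyclopropanation: the titanacyclopropane formed from EtMgBr and Ti(OiPr)4 should add twice to the ester on tertiary C6, which is far less shielded than the neopentyl-type ester on quaternary C1, and the trans relationship of the new alkoxide to the remaining ester rules out lactonisation.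

Step 3
Reactants: 6 methyl (4R,5S)-4-[(benzyloxy)methyl]-5-(1-hydroxycyclopropyl)-2,2-dimethyl-1,3-dioxolane-4-carboxylate
Product: 7 (4R,5S)-4-[(benzyloxy)methyl]-5-(1-hydroxycyclopropyl)-2,2-dimethyl-1,3-dioxolane-4-carbaldehyde
Conditions: iBu2AlH (2.3 equiv), CH2Cl2, −78 °C; MeOH, then aq potassium sodium tartrate
Reagents that add atoms: none
Why: Partial reduction of an ester: after the first equivalent has deprotonated the cyclopropanol, iBu2AlH adds once to the α-alkoxy ester and the chelated aluminium hemiacetal should persist at −78 °C, so the non-enolisable C2 aldehyde is released only on work-up.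

Step 4
Reactants: 7 (4R,5S)-4-[(benzyloxy)methyl]-5-(1-hydroxycyclopropyl)-2,2-dimethyl-1,3-dioxolane-4-carbaldehyde
Product: 9 (3aR,7R,7aS)-7a-[(benzyloxy)methyl]-7-hydroxy-2,2-dimethylhexahydro-1,3-benzodioxol-4-one (trans-fused O1/O6 acetonide, C5 ketone, C2–OH trans to O1), via ethylzinc homoenolate 8 (not isolated)
Conditions: Et2Zn (1.05 equiv), 2,2′-bipyridine (1.1 equiv), DMSO–THF, 0.02 M, 25 → 45 °C; aq NH4Cl
Reagents that add atoms: none
Why: Proposed new method: Et2Zn deprotonates the cyclopropanol, and the zinc cyclopropoxide should undergo strain-releasing β-carbon elimination of the C5–C3 bond to the β-zincio ketone 8, whose C3–Zn bond then adds to the C2 aldehyde held on the same dioxolane. The closest known reaction types are the Et2Zn-mediated ring opening of cyclopropanols to zinc ketone homoenolates and the addition of zinc and titanium homoenolates to aldehydes between two molecules. The cyclohexanone ring closes in the 6-exo-trig mode, C3 attacking a carbonyl whose C=O bond is exocyclic to the ring being formed. The new stereocentre C2 is controlled by the trans-dioxolane, which fixes O1 equatorial and C7 axial in a chair transition state: the forming C2–C3 bond is antiperiplanar to C1–O1 and the zinc-bound aldehyde oxygen takes the equatorial site, where it avoids 1,3-diaxial contacts and can be chelated together with the benzyl ether oxygen on C7, giving the 2R alcohol trans to O1. The step needs transfer of C3 and not of ethyl, no enolisation and retention at C6: the aldehyde on quaternary C1 cannot enolise and is activated by its α-oxygen, uncatalysed ethyl transfer from zinc is slow whereas C3 is delivered within the ring-forming array, and the weakly basic zinc alkoxides in dilute solution should not epimerise C6.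

Step 5
Reactants: 9 (3aR,7R,7aS)-7a-[(benzyloxy)methyl]-7-hydroxy-2,2-dimethylhexahydro-1,3-benzodioxol-4-one; 10 tert-butyldimethylsilyl trifluoromethanesulfonate
Product: 11 (3aR,7R,7aR)-7a-[(benzyloxy)methyl]-7-[(tert-butyldimethylsilyl)oxy]-2,2-dimethylhexahydro-1,3-benzodioxol-4-one
Conditions: TBSOTf (1.3 equiv), 2,6-lutidine, CH2Cl2, −78 → 0 °C
Reagents that add atoms: tert-butyldimethylsilyl trifluoromethanesulfonate, CC(C)(C)[Si](C)(C)OS(=O)(=O)C(F)(F)F
Why: Silylation of a secondary alcohol with a silyl triflate and a hindered pyridine base, which is fast at low temperature and too weakly basic to enolise the C5 ketone or epimerise C6.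

Step 6
Reactants: 11 (3aR,7R,7aR)-7a-[(benzyloxy)methyl]-7-[(tert-butyldimethylsilyl)oxy]-2,2-dimethylhexahydro-1,3-benzodioxol-4-one
Product: 12 (3aS,4S,7R,7aR)-7a-[(benzyloxy)methyl]-7-[(tert-butyldimethylsilyl)oxy]-2,2-dimethylhexahydro-1,3-benzodioxol-4-ol (axial C5–OH, cis to O6)
Conditions: LiBH(sBu)3 (1.3 equiv), THF, −78 °C; H2O quench
Reagents that add atoms: none
Why: Sterically controlled hydride reduction of a cyclohexanone: the trans-fused dioxolane locks C7H2OBn axial on C1, 1,3-diaxial to the axial trajectory at C5, so the bulky borohydride should attack equatorially and give the axial (5S) alcohol, the epimer required for inversion in step 7.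

Step 7
Reactants: 12 (3aS,4S,7R,7aR)-7a-[(benzyloxy)methyl]-7-[(tert-butyldimethylsilyl)oxy]-2,2-dimethylhexahydro-1,3-benzodioxol-4-ol; 13 benzoic acid
Product: 14 (3aS,4R,7R,7aR)-7a-[(benzyloxy)methyl]-7-[(tert-butyldimethylsilyl)oxy]-2,2-dimethylhexahydro-1,3-benzodioxol-4-yl benzoate (equatorial C5–OBz, trans to O6)
Conditions: PPh3, diisopropyl azodicarboxylate (DIAD), PhCO2H, toluene, 0 °C → rt
Reagents that add atoms: benzoic acid, OC(=O)c1ccccc1
Why: Mitsunobu reaction: the axial C5 hydroxyl is activated as its oxyphosphonium ion and displaced by benzoate in an SN2 process with inversion, which should give the equatorial 5R benzoate of the target.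

Step 8
Reactants: 14 (3aS,4R,7R,7aR)-7a-[(benzyloxy)methyl]-7-[(tert-butyldimethylsilyl)oxy]-2,2-dimethylhexahydro-1,3-benzodioxol-4-yl benzoate
Product: 15 (3aS,4R,7R,7aR)-7-[(tert-butyldimethylsilyl)oxy]-7a-(hydroxymethyl)-2,2-dimethylhexahydro-1,3-benzodioxol-4-yl benzoate
Conditions: H2 (1 atm), 10% Pd on carbon, EtOAc, rt
Reagents that add atoms: none
Why: Hydrogenolysis of a benzyl ether over palladium in a neutral aprotic solvent, conditions under which benzoate, silyl ether and acetonide should be untouched.

Step 9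
Reactants: 15 (3aS,4R,7R,7aR)-7-[(tert-butyldimethylsilyl)oxy]-7a-(hydroxymethyl)-2,2-dimethylhexahydro-1,3-benzodioxol-4-yl benzoate; 16 benzoyl chloride
Product: 17 [(3aS,4R,7R,7aR)-4-(benzoyloxy)-7-[(tert-butyldimethylsilyl)oxy]-2,2-dimethylhexahydro-1,3-benzodioxol-7a-yl]methyl benzoate
Conditions: PhCOCl (1.3 equiv), pyridine, DMAP (cat.), CH2Cl2, 0 °C → rt
Reagents that add atoms: benzoyl chloride, O=C(Cl)c1ccccc1
Why: Acylation (nucleophilic acyl substitution) of the primary C7 hydroxyl, the only free hydroxyl in the molecule.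

Step 10
Reactants: 17 [(3aS,4R,7R,7aR)-4-(benzoyloxy)-7-[(tert-butyldimethylsilyl)oxy]-2,2-dimethylhexahydro-1,3-benzodioxol-7a-yl]methyl benzoate
Product: 18 [(1S,2S,3R,6R)-3-(benzoyloxy)-1,2,6-trihydroxycyclohexyl]methyl benzoate (target; 1S,2R,5R,6S in the route numbering)
Conditions: CF3CO2H–H2O (9:1), 0 °C → rt
Reagents that add atoms: none
Why: Acid-catalysed hydrolysis should cleave the strained trans-fused isopropylidene ketal and the silyl ether in one operation, while the benzoates are stable and acyl migration, a base-promoted process, is not expected in aqueous acid.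

Compound list
1 | dimethyl (4R,5R)-2,2-dimethyl-1,3-dioxolane-4,5-dicarboxylate (acetonide of dimethyl L-tartrate) | COC(=O)[C@@H]1OC(C)(C)O[C@H]1C(=O)OC | starting material
2 | benzyl chloromethyl ether | ClCOCc1ccccc1 | starting material
3 | lithium enolate of 1 (enolate at the future C1, R ester carbon C6 unchanged) | COC(=O)[C@@H]1OC(C)(C)OC1=C(OC)O[Li] | intermediate
4 | dimethyl (4R,5R)-4-[(benzyloxy)methyl]-2,2-dimethyl-1,3-dioxolane-4,5-dicarboxylate (esters trans) | COC(=O)[C@@H]1OC(C)(C)O[C@@]1(COCc2ccccc2)C(=O)OC | intermediate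
5 | ethylmagnesium bromide | CC[Mg]Br | starting material
6 | methyl (4R,5S)-4-[(benzyloxy)methyl]-5-(1-hydroxycyclopropyl)-2,2-dimethyl-1,3-dioxolane-4-carboxylate | OC1(CC1)[C@@H]2OC(C)(C)O[C@@]2(COCc3ccccc3)C(=O)OC | intermediate
7 | (4R,5S)-4-[(benzyloxy)methyl]-5-(1-hydroxycyclopropyl)-2,2-dimethyl-1,3-dioxolane-4-carbaldehyde (key-step precursor; CHO trans to the cyclopropanol) | OC1(CC1)[C@@H]2OC(C)(C)O[C@@]2(COCc3ccccc3)C=O | intermediate
8 | ethylzinc homoenolate: ethyl(3-oxopropyl)zinc with the C5 ketone on C6 of the dioxolane aldehyde | CC[Zn]CCC(=O)[C@@H]1OC(C)(C)O[C@@]1(COCc2ccccc2)C=O | intermediate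
9 | (3aR,7R,7aS)-7a-[(benzyloxy)methyl]-7-hydroxy-2,2-dimethylhexahydro-1,3-benzodioxol-4-one (trans-fused 2,3-acetonide of 3-(benzyloxymethyl)-2,3,4-trihydroxycyclohexanone) | c1ccccc1COC[C@]2(OC(C)(C)O3)[C@H](O)CCC(=O)[C@@H]23 | intermediate
10 | tert-butyldimethylsilyl trifluoromethanesulfonate | CC(C)(C)[Si](C)(C)OS(=O)(=O)C(F)(F)F | starting material
11 | (3aR,7R,7aR)-7a-[(benzyloxy)methyl]-7-[(tert-butyldimethylsilyl)oxy]-2,2-dimethylhexahydro-1,3-benzodioxol-4-one | c1ccccc1COC[C@]2(OC(C)(C)O3)[C@H](O[Si](C)(C)C(C)(C)C)CCC(=O)[C@@H]23 | intermediate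
12 | (3aS,4S,7R,7aR)-7a-[(benzyloxy)methyl]-7-[(tert-butyldimethylsilyl)oxy]-2,2-dimethylhexahydro-1,3-benzodioxol-4-ol | c1ccccc1COC[C@]2(OC(C)(C)O3)[C@H](O[Si](C)(C)C(C)(C)C)CC[C@H](O)[C@@H]23 | intermediate
13 | benzoic acid | OC(=O)c1ccccc1 | starting material
14 | (3aS,4R,7R,7aR)-7a-[(benzyloxy)methyl]-7-[(tert-butyldimethylsilyl)oxy]-2,2-dimethylhexahydro-1,3-benzodioxol-4-yl benzoate | c1ccccc1COC[C@]2(OC(C)(C)O3)[C@H](O[Si](C)(C)C(C)(C)C)CC[C@@H](OC(=O)c4ccccc4)[C@@H]23 | intermediate
15 | (3aS,4R,7R,7aR)-7-[(tert-butyldimethylsilyl)oxy]-7a-(hydroxymethyl)-2,2-dimethylhexahydro-1,3-benzodioxol-4-yl benzoate | OC[C@]1(OC(C)(C)O2)[C@H](O[Si](C)(C)C(C)(C)C)CC[C@@H](OC(=O)c3ccccc3)[C@@H]12 | intermediate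
16 | benzoyl chloride | O=C(Cl)c1ccccc1 | starting material
17 | [(3aS,4R,7R,7aR)-4-(benzoyloxy)-7-[(tert-butyldimethylsilyl)oxy]-2,2-dimethylhexahydro-1,3-benzodioxol-7a-yl]methyl benzoate | O=C(OC[C@]1(OC(C)(C)O2)[C@H](O[Si](C)(C)C(C)(C)C)CC[C@@H](OC(=O)c3ccccc3)[C@@H]12)c4ccccc4 | intermediate
18 | [(1S,2S,3R,6R)-3-(benzoyloxy)-1,2,6-trihydroxycyclohexyl]methyl benzoate | O=C(OC[C@]1(O)[C@H](O)CC[C@@H](OC(=O)c2ccccc2)[C@@H]1O)c1ccccc1 | target

Total step count: 10
Longest linear sequence: 10 steps (1 → 18)

Steps most likely to fail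

Step 4 (bears the label). The homoenolate may open without closing (protonation to the ethyl ketone), ethyl may be transferred to the aldehyde, closure may go through the other chair and give the C2 epimer, or the product may epimerise at C6 on prolonged exposure to the zinc alkoxide. The fallback uses known reactions only, sets out from aldehyde 7 and returns at hydroxy ketone 9. CH2=CHMgBr (3 equiv, THF, −78 °C) should add to the magnesium chelate of O1 and the aldehyde oxygen from the side of C7 and give the 2R allylic alcohol F1, which already contains the C2–C3 bond. FeCl3 in DMF at 0 °C opens the cyclopropanol oxidatively to the β-chloro ketone F2, and Et3N eliminates HCl to the vinyl ketone F3. Ring-closing metathesis with the second-generation Grubbs catalyst, (H2IMes)(PCy3)Cl2Ru=CHPh, in CH2Cl2 at 40 °C forms C3=C4 and the cyclohexenone F4. Conjugate reduction with [(Ph3P)CuH]6 in toluene, which leaves the benzyl ether alone, gives 9.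

Step 2. Site selection between the two esters may be incomplete, with cyclopropanation of the hindered ester or of both. The fallback sets out from diester 4 and returns at cyclopropanol ester 6; it differentiates the esters by amide formation and builds the three-membered ring from an enol ether. AlMe3 with MeNH(OMe)·HCl in CH2Cl2 converts only the accessible C6 ester to the Weinreb amide F5. MeMgBr (THF, −78 → 0 °C) gives the methyl ketone F6. LiN(SiMe3)2 with Me3SiCl at −78 °C gives the kinetic trimethylsilyl enol ether F7. Furukawa–Simmons–Smith cyclopropanation (Et2Zn, CH2I2, CH2Cl2, 0 °C) gives the siloxycyclopropane F8, and K2CO3 in MeOH removes the silyl group to give 6.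

Step 7. The axial oxyphosphonium ion may undergo anti elimination toward C4 or C6 in place of substitution, or the hindered alcohol may be acylated with retention. The fallback sets out from alcohol 12 and returns at benzoate 14; it separates activation from substitution. Tf2O and pyridine in CH2Cl2 at −20 °C give the C5 triflate F9, and tetrabutylammonium benzoate in toluene at rt displaces it with inversion to give 14.

Further compounds
F1 | step 4 | (1R)-1-[(4S,5S)-4-[(benzyloxy)methyl]-5-(1-hydroxycyclopropyl)-2,2-dimethyl-1,3-dioxolan-4-yl]prop-2-en-1-ol | OC1(CC1)[C@@H]2OC(C)(C)O[C@@]2(COCc3ccccc3)[C@H](O)C=C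
F2 | step 4 | β-chloro ketone: F1 with the cyclopropanol opened to a C5 ketone carrying CH2CH2Cl | ClCCC(=O)[C@@H]1OC(C)(C)O[C@@]1(COCc2ccccc2)[C@H](O)C=C
F3 | step 4 | vinyl ketone: C5 acryloyl group on C6 and (2R)-1-hydroxyallyl group on C1 of the trans-dioxolane | C=CC(=O)[C@@H]1OC(C)(C)O[C@@]1(COCc2ccccc2)[C@H](O)C=C
F4 | step 4 | cyclohexenone: 9 with a C3=C4 double bond | c1ccccc1COC[C@]2(OC(C)(C)O3)[C@H](O)C=CC(=O)[C@@H]23
F5 | step 2 | Weinreb amide: 4 with the C6 ester replaced by C(=O)N(OMe)Me | CON(C)C(=O)[C@@H]1OC(C)(C)O[C@@]1(COCc2ccccc2)C(=O)OC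
F6 | step 2 | methyl ketone: 4 with the C6 ester replaced by acetyl | CC(=O)[C@@H]1OC(C)(C)O[C@@]1(COCc2ccccc2)C(=O)OC
F7 | step 2 | trimethylsilyl enol ether of F6 (terminal C=CH2) | C=C(O[Si](C)(C)C)[C@@H]1OC(C)(C)O[C@@]1(COCc2ccccc2)C(=O)OC
F8 | step 2 | trimethylsilyl ether of cyclopropanol 6 | C[Si](C)(C)OC1(CC1)[C@@H]2OC(C)(C)O[C@@]2(COCc3ccccc3)C(=O)OC
F9 | step 7 | C5 trifluoromethanesulfonate of alcohol 12 (axial, 5S) | c1ccccc1COC[C@]2(OC(C)(C)O3)[C@H](O[Si](C)(C)C(C)(C)C)CC[C@H](OS(=O)(=O)C(F)(F)F)[C@@H]23
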